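The data are calculated from invented constants; scatter was added.

**The constants.** No equilibrium constant is given, but the earlier runs hold one. One target or one isomer of the product counts as two units of starting material, so the bound share is tied to the square of the free share.

| setting | red | amber | flask |
|---|---|---|---|
| starting material | 0.14 M | 0.22 M | 0.10 M |
| remark | run made earlier | run made earlier |  |
| time |  |  | 15 d |

| run | time / d | target / % | isomer of the product / % |
|---|---|---|---|
| red | 1.25 | 29.3 | 33.2 |
| red | 2.08 | 27.6 | 34.4 |
| red | 3.00 | 28.2 | 34.7 |
| red | 5.00 | 28.9 | 34.3 |
| red | 10.0 | 29.0 | 34.4 |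
| red | 15.0 | 28.6 | 34.4 |
| amber | 1.25 | 32.0 | 36.9 |
| amber | 2.08 | 32.4 | 37.2 |
| amber | 3.00 | 31.7 | 37.3 |
| amber | 5.00 | 31.2 | 37.6 |
| amber | 10.0 | 32.0 | 38.2 |
| amber | 15.0 | 31.1 | 37.2 |

(readings scatter by 0.5 percentage points)

- percent here means starting material units held: one target or isomer of the product counts as two

1. target at 15 d, in percent of the starting material charged
2. isomer of the product at 15 d, in percent of the starting material charged

**Two ways.** The red run, averaged from 5.00 d on, leaves a free share of 36.8 %. Bound share over free share squared times charge then gives 33.3 M⁻¹. The amber run, at another charge, leaves 30.9 % and gives 32.9 M⁻¹, close to the red value. Their mean, 33.1 M⁻¹, is the holding number: bound share divided by free share squared times charge, a form of the equilibrium constant.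

**Time.** The isomer of the product in the red run reads level, within the scatter, from 2.08 d on. Scaled by the charges, that span becomes 2.91 d for the flask, and 15 d holds 5.15 such spans, so the flask is read at rest.

**Own reckoning.** At 0.10 M the holding number gives a free share of 41.9 %. The runs split the bound rest at 1.20 isomer per target, which makes 26.5 % target and 31.6 % isomer of the product.

**The forecast.** Holding that “the plateaus are equilibrium”, the forecast says 26.6 % target (25.6 % to 27.6 %) and 31.6 % isomer of the product (30.6 % to 32.6 %).

**The flask.** After 15 d the flask holds 26.3 % target and 31.6 % isomer of the product, inside both ranges of the forecast.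

    2 starting material ⇌ target (K = 7.40 M⁻¹, k = 2.00 M⁻¹ h⁻¹)
    target ⇌ isomer of the product (K = 1.20, k = 0.0880 h⁻¹)

With the time held at 15 d, the nearest charges at which the isomer share has moved by 5 points are 0.0568 M and 0.189 M. At the upper charge the holding number gives a free share of 32.8 % and 36.7 % isomer of the product.

**Second flask.** At 0.40 M the holding number gives a free share of 24.0 %, with 34.5 % target and 41.5 % isomer of the product. That flask holds 24.1 % starting material, 34.5 % target and 41.4 % isomer of the product at 15.0 d.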